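The constants used here are those of an exercise; the rest is arithmetic.

We want the leader.

all flasks: substrate 0.020 M; coupling partner 0.0240 M; free catalyst 1.0 mM

|  | time |
|---|---|
| ochre | 10 min |
| violet | 5.0 min |
| grey | 2.5 min |

1. which of these there is most of at the end, counted by the substrate in it, ochre (target / substrate / catalyst intermediate B / side product)
2. which of these there is most of at the end, counted by the substrate in it, violet (target / substrate / catalyst intermediate B / side product)
3. which of these there is most of at the end, counted by the substrate in it, grey (target / substrate / catalyst intermediate B / side product)
4. final amount of the leader among these, as a percentage of the substrate charged, in ochre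
5. final amount of the leader among these, as a percentage of the substrate charged, in violet
6. final amount of the leader among these, as a percentage of the substrate charged, in grey

- percent here means substrate units held: one side product or self-condensation product counts as two
- where a step has two of a species, its rate is k times that concentration squared, and two are used at each turn
- run time (ochre): 10 min

    coupling partner + free catalyst ⇌ catalyst intermediate A (K1 = 22.3 /M, k1 = 151 /M/s)
    substrate + catalyst intermediate A ⇌ catalyst intermediate B (K2 = 112 /M, k2 = 110 /M/s)
    catalyst intermediate B → free catalyst + target (k3 = 3.51 /s)
    substrate + target → side product (k4 = 2.45 /M/s)
    2 substrate → self-condensation product (k5 = 0.0105 /M/s)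

Target is made by the catalyst and lost to substrate. Both rates carry [substrate], so it cancels from their ratio. Catalyst intermediate B goes on to target at 3.51 /s and falls back at 0.982 /s, so 78.1% of it goes forward, and catalyst intermediate A makes target with an effective constant 86.0 /M/s. Target is lost to substrate with constant 2.45 /M/s.

We therefore carry the full ceiling, the [target] at which making and loss balance with the whole catalyst charge as catalyst intermediate A: 35.1 mM. A flask's ceiling is this times the share of catalyst held as catalyst intermediate A.

We take the binding of coupling partner as equilibrated, with equilibrium constant 22.3 /M. At the charge the share is 34.9%, so the ceiling is 12.2 mM, lower than the substrate charge. Our first number is target at that ceiling: 61.2% target, 38.8% side product.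

The weak link is the coupling partner held at its charge. Each turn uses one, and each side product holds two substrate, so the partner left is [coupling partner] at charge minus half the sum of substrate charged and final target. Passing this through the ceiling repeatedly gives:

| Target taken | Coupling partner left | New ceiling |
|---|---|---|
| 12.2 mM | 7.88 mM | 5.25 mM |
| 5.25 mM | 11.4 mM | 7.10 mM |
| 7.10 mM | 10.5 mM | 6.63 mM |

We commit to 33.2% target and 66.8% side product. With target at its ceiling, substrate has two equal pseudo-first-order drains, so its half-life is 21.3 s. Grey's time is 7.03 half-lives, which leaves about 0.765% of the substrate, so we expect side product to lead in each flask.

The forecast says side product in ochre, side product in violet and side product in grey, at 66%, 66% and 65.5%, on the ground that “the reaction of target with substrate competes on level terms”.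

The flasks give side product at 67.9% in ochre, side product at 67.9% in violet and side product at 67.1% in grey.

Taking away the reverse step, catalyst intermediate A to coupling partner + free catalyst, has the largest single effect: ochre's side product goes from 67.9% to 41.2% and the leader changes. Catalyst intermediate A stands at 19.3% of the catalyst charged in ochre at the end, so that flask's ceiling is 6.77 mM, and its target stands lower, at 6.27 mM.

Take the neighbour of violet charged with 0.0050 M of substrate. Even if every substrate cost one coupling partner, its ceiling is 10.4 mM, twice the charge, so target should lead. That flask gives target at 70.5%, with side product at 29.4%.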